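**Retrosynthetic overview**
- Target ⇒ cis-fused 6-aryl-3,7-dioxabicyclo[3.3.0]octan-2-one + (3,4,5-trimethoxyphenyl)lithium: one acyl addition unmasks the aryl ketone and the CH2OH together; the ring fusion holds the 3,4-cis pair.
- Bicyclic lactone ⇒ aryl-cyclopropane-fused γ-lactone + formaldehyde: formal [3+2] ring expansion of the donor–acceptor C–C bond; inversion at the benzylic carbon gives the all-cis array.
- Cyclopropane lactone ⇒ E-cinnamyl diazoacetate by catalytic asymmetric intramolecular cyclopropanation: cyclopropane and lactone rings close in the same operation and fix the absolute configuration.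
- Diazo ester ⇒ 3,4-dimethoxycinnamyl alcohol ⇒ methyl 3,4-dimethoxycinnamate.
- Ring order: cyclopropane + γ-lactone (together) → oxolane (cyclopropane consumed) → lactone opened in the last step.

Assumption: the target is the open γ-hydroxy ketone as drawn, (3R,4R,5R) in oxolan-3-yl numbering, with aryl, CH2OH and aroyl all on one face of the oxolane; compounds 1 and 7 are taken as catalogue chemicals.

**Route**

Step 1
Reactants: 1 methyl (E)-3-(3,4-dimethoxyphenyl)prop-2-enoate
Product: 2 (E)-3-(3,4-dimethoxyphenyl)prop-2-en-1-ol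
Conditions: DIBAL-H (i-Bu2AlH, 2.2 equiv), CH2Cl2, −78 °C; aq. Rochelle salt
Reagents that add atoms: none
Why: 1,2-hydride reduction of an α,β-unsaturated ester by DIBAL-H gives the allylic alcohol and leaves the E-alkene untouched; no stereocentre is formed.

Step 2
Reactants: 2 (E)-3-(3,4-dimethoxyphenyl)prop-2-en-1-ol
Product: 4 (E)-3-(3,4-dimethoxyphenyl)prop-2-en-1-yl 2-diazoacetate, via bromoacetate 3 (not isolated)
Conditions: BrCH2COBr (1.3 equiv), NaHCO3, MeCN, 0 °C; then TsNHNHTs (2 equiv), DBU (5 equiv), 0 °C, same flask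
Reagents that add atoms: bromoacetyl bromide BrCC(Br)=O; N,N'-ditosylhydrazine Cc1ccc(cc1)S(=O)(=O)NNS(=O)(=O)c1ccc(C)cc1
Why: O-acylation followed by the Fukuyama diazoacetate synthesis (N-alkylation of ditosylhydrazine by the bromoacetate, then base-induced loss of two sulfinates) gives the diazo ester under mild conditions that the electron-rich cinnamyl ester tolerates; no stereocentre is formed.

Step 3
Reactants: 4 (E)-3-(3,4-dimethoxyphenyl)prop-2-en-1-yl 2-diazoacetate
Product: 5 (1S,5R,6R)-6-(3,4-dimethoxyphenyl)-3-oxabicyclo[3.1.0]hexan-2-one (aryl trans to the lactone CH2)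
Conditions: Rh2(4R-MPPIM)4 (1 mol %), CH2Cl2, reflux, 4 added over 10 h
Reagents that add atoms: none
Why: Doyle-type asymmetric intramolecular cyclopropanation with dirhodium tetrakis[methyl (4R)-2-oxo-1-(3-phenylpropanoyl)imidazolidine-4-carboxylate]: the metal carbene adds to the tethered E-alkene and closes the cyclopropane and the γ-lactone in one event; the alkene geometry fixes aryl trans to the lactone CH2, and the R-ligand catalyst selects the face giving (1S,5R,6R) (the S-ligand series gives the 1R,5S sense; about 95% ee is known for trans-3-arylallyl diazoacetates).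

Step 4
Reactants: 5 (1S,5R,6R)-6-(3,4-dimethoxyphenyl)-3-oxabicyclo[3.1.0]hexan-2-one
Product: 6 (1R,5R,6R)-6-(3,4-dimethoxyphenyl)-3,7-dioxabicyclo[3.3.0]octan-2-one (cis-fused; aryl endo, cis to the lactone CH2)
Conditions: monomeric CH2O (from cracked paraformaldehyde, 3 equiv), Sn(OTf)2 (10 mol %), 4 Å MS, CH2Cl2, −40 to 0 °C
Reagents that add atoms: formaldehyde C=O
Why: Proposed new method: formal [3+2] cycloaddition of a donor–acceptor cyclopropane with an aldehyde, here with a single lactone acceptor and formaldehyde (closest known reaction: the Sn(OTf)2-catalysed annulation of 2-arylcyclopropane-1,1-diesters with aldehydes, which runs with inversion at the donor carbon); the Lewis acid on the lactone carbonyl polarises the strained C1–C6 bond toward the dimethoxybenzyl carbon, the formaldehyde oxygen opens it from the rear (inversion at C6), and the tin enolate closes on the oxocarbenium carbon on the only face that allows a cis-fused ring, so C5 is untouched, C1 is set by the ring fusion and the inverted C6 places the aryl group endo (all-cis).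

Step 5
Reactants: 6 (1R,5R,6R)-6-(3,4-dimethoxyphenyl)-3,7-dioxabicyclo[3.3.0]octan-2-one; 7 5-bromo-1,2,3-trimethoxybenzene
Product: 10 [(3R,4R,5R)-5-(3,4-dimethoxyphenyl)-4-(hydroxymethyl)oxolan-3-yl](3,4,5-trimethoxyphenyl)methanone, via aryllithium 8 (not isolated), via lithium lactolate 9 (not isolated)
Conditions: 7 (1.15 equiv), n-BuLi (1.1 equiv), THF, −78 °C, 30 min; then 6, −78 °C, 1 h; AcOH/THF quench at −78 °C
Reagents that add atoms: none
Why: nucleophilic acyl addition of an aryllithium (from bromine–lithium exchange) to a γ-lactone stops at the tetrahedral lithium lactolate 9, which blocks a second addition at −78 °C, and the cold acetic acid quench releases the γ-hydroxy ketone without epimerising the α-carbon, so the three stereocentres of 6 are carried over unchanged.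

**Compound list**

1 | methyl (E)-3-(3,4-dimethoxyphenyl)prop-2-enoate | COC(=O)/C=C/c1ccc(OC)c(OC)c1 | starting material
2 | (E)-3-(3,4-dimethoxyphenyl)prop-2-en-1-ol | OC/C=C/c1ccc(OC)c(OC)c1 | intermediate
3 | (E)-3-(3,4-dimethoxyphenyl)prop-2-en-1-yl 2-bromoacetate | BrCC(=O)OC/C=C/c1ccc(OC)c(OC)c1 | intermediate
4 | (E)-3-(3,4-dimethoxyphenyl)prop-2-en-1-yl 2-diazoacetate | [N-]=[N+]=CC(=O)OC/C=C/c1ccc(OC)c(OC)c1 | intermediate
5 | (1S,5R,6R)-6-(3,4-dimethoxyphenyl)-3-oxabicyclo[3.1.0]hexan-2-one | COc1ccc([C@@H]2[C@H]3COC(=O)[C@@H]23)cc1OC | intermediate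
6 | (1R,5R,6R)-6-(3,4-dimethoxyphenyl)-3,7-dioxabicyclo[3.3.0]octan-2-one | COc1ccc([C@@H]2OC[C@@H]3C(=O)OC[C@H]23)cc1OC | intermediate
7 | 5-bromo-1,2,3-trimethoxybenzene | COc1cc(Br)cc(OC)c1OC | starting material
8 | (3,4,5-trimethoxyphenyl)lithium | [Li]c1cc(OC)c(OC)c(OC)c1 | intermediate
9 | lithium (1R,5R,6R)-6-(3,4-dimethoxyphenyl)-2-(3,4,5-trimethoxyphenyl)-3,7-dioxabicyclo[3.3.0]octan-2-olate (C2 epimers) | [Li+].COc1ccc([C@@H]2OC[C@@H]3C([O-])(c4cc(OC)c(OC)c(OC)c4)OC[C@H]23)cc1OC | intermediate
10 | [(3R,4R,5R)-5-(3,4-dimethoxyphenyl)-4-(hydroxymethyl)oxolan-3-yl](3,4,5-trimethoxyphenyl)methanone | COc1ccc([C@@H]2OC[C@H](C(=O)c3cc(OC)c(OC)c(OC)c3)[C@@H]2CO)cc1OC | target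

**Totals**
Total step count: 5. Longest linear sequence: 5 steps (1 → 2 → 4 → 5 → 6 → 10); 7 enters in the last step.

**Steps most likely to fail**

Step 4 (most at risk). A single lactone acceptor may be too weakly activating. The dimethoxybenzyl cation may also form freely, which would erode the inversion or let the endo aryl epimerise to exo. Fallback from 5, back at 6: hydrate the donor–acceptor bond (Sc(OTf)3 5 mol %, H2O/THF, 0 °C; water enters at the benzylic carbon with inversion, and any epimer is removed by chromatography) to (4R)-4-[(R)-(3,4-dimethoxyphenyl)(hydroxy)methyl]oxolan-2-one F1. Convert it with MOMCl/i-Pr2NEt into the formaldehyde acetal (4R)-4-[(R)-(3,4-dimethoxyphenyl)(methoxymethoxy)methyl]oxolan-2-one F2. Treat F2 with Et3N/TMSOTf (CH2Cl2, −78 to −20 °C): soft enolisation of the lactone and capture of the oxocarbenium ion released from the acetal (intramolecular Mukaiyama-type alkylation) close the oxolane cis-fused. The benzylic C–O bond is formed before the ring closure and is not broken again, and the sequence returns to 6.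

Step 5. The aryllithium may enolise the lactone or add twice, and the all-cis ketone can epimerise at its α-carbon if it meets base. Fallback from 6, back at 10: reduce with DIBAL-H (CH2Cl2, −78 °C) to the lactol (1R,5R,6R)-6-(3,4-dimethoxyphenyl)-3,7-dioxabicyclo[3.3.0]octan-2-ol F3. Add aryllithium 8 (2.5 equiv, THF, −78 to 0 °C) to its open hydroxy aldehyde form to give the diol [(2R,3R,4R)-2-(3,4-dimethoxyphenyl)-4-[hydroxy(3,4,5-trimethoxyphenyl)methyl]oxolan-3-yl]methanol F4. Oxidise only the benzylic secondary alcohol with MnO2 (CH2Cl2, rt). This reaches 10 under neutral conditions, so the ketone never sees base.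

Step 3. The enantioselectivity, the facial sense (assigned by analogy and to be checked on 5 by chiral HPLC) and the supply of the R-ligand catalyst are the weak points. Fallback from 2, back at 5: Sharpless epoxidation (Ti(OiPr)4, L-(+)-DIPT, t-BuOOH, 4 Å MS, CH2Cl2, −20 °C) gives [(2S,3S)-3-(3,4-dimethoxyphenyl)oxiran-2-yl]methanol F5. TBSCl/imidazole gives tert-butyl{[(2S,3S)-3-(3,4-dimethoxyphenyl)oxiran-2-yl]methoxy}dimethylsilane F6. Wadsworth–Emmons cyclopropanation with triethyl phosphonoacetate/NaOtBu (toluene, 110 °C; SN2 attack at each epoxide carbon, double inversion) gives ethyl (2R,3R)-2-{[tert-butyl(dimethyl)silyl]oxymethyl}-3-(3,4-dimethoxyphenyl)cyclopropane-1-carboxylate F7. TBAF, then catalytic NaOEt in EtOH, epimerises C1 and lactonises the ester that is cis to CH2OH, returning to 5.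

**Further compounds**

F1 | step 4 | (4R)-4-[(R)-(3,4-dimethoxyphenyl)(hydroxy)methyl]oxolan-2-one | COc1ccc([C@H](O)[C@H]2COC(=O)C2)cc1OC
F2 | step 4 | (4R)-4-[(R)-(3,4-dimethoxyphenyl)(methoxymethoxy)methyl]oxolan-2-one | COc1ccc([C@H](OCOC)[C@H]2COC(=O)C2)cc1OC
F3 | step 5 | (1R,5R,6R)-6-(3,4-dimethoxyphenyl)-3,7-dioxabicyclo[3.3.0]octan-2-ol (anomer mixture) | COc1ccc([C@@H]2OC[C@@H]3C(O)OC[C@H]23)cc1OC
F4 | step 5 | [(2R,3R,4R)-2-(3,4-dimethoxyphenyl)-4-[hydroxy(3,4,5-trimethoxyphenyl)methyl]oxolan-3-yl]methanol (carbinol epimers) | COc1ccc([C@@H]2OC[C@H](C(O)c3cc(OC)c(OC)c(OC)c3)[C@@H]2CO)cc1OC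
F5 | step 3 | [(2S,3S)-3-(3,4-dimethoxyphenyl)oxiran-2-yl]methanol | OC[C@@H]1O[C@H]1c1ccc(OC)c(OC)c1
F6 | step 3 | tert-butyl{[(2S,3S)-3-(3,4-dimethoxyphenyl)oxiran-2-yl]methoxy}dimethylsilane | CC(C)(C)[Si](C)(C)OC[C@@H]1O[C@H]1c1ccc(OC)c(OC)c1
F7 | step 3 | ethyl (2R,3R)-2-{[tert-butyl(dimethyl)silyl]oxymethyl}-3-(3,4-dimethoxyphenyl)cyclopropane-1-carboxylate (C1 epimers) | CCOC(=O)C1[C@H](CO[Si](C)(C)C(C)(C)C)[C@H]1c1ccc(OC)c(OC)c1
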